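You will want to take G off Z one for one here, as if each G charged put one Z out of work. That is the trap in this flask.

common to all: X 45 mM (fed, over 20 min); Z 0.1 mol%

| charge | G | remark | time |
|---|---|---|---|
| beta | 14 µM | run made earlier; the fed solution adds 0.10 times the starting volume |  |
| epsilon | 22 µM | run made earlier; the fed solution adds 0.10 times the starting volume |  |
| flask | 29 µM | the fed solution adds 0.10 times the starting volume | 4.0 h |

| run | time / h | E / % |
|---|---|---|
| beta | 0.500 | 22.7 |
| beta | 1.00 | 38.5 |
| beta | 2.00 | 45.5 |
| beta | 3.00 | 44.7 |
| epsilon | 0.500 | 22.3 |
| epsilon | 1.00 | 37.2 |
| epsilon | 2.00 | 45.1 |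
| epsilon | 3.00 | 43.6 |

(each reading ± 0.5 percentage points)

- in percentages every species weighs as the X in it: one Q counts as two
- charges are per starting volume, the dose included; the dosed solution carries all of it
- the numbers in the tables scatter with a standard deviation of 0.5 percentage points
- what may be going on: X + Z <-> J; J <-> Z + E; Z + G <-> D; Z -> L; 2 X -> Q

- the moment within 4.0 h at which there is most E
- the amount of E, in percent of the X charged, at that time
- earliest time at which at least nineteen twentieths of that best amount are there
- latest time at which they still are

The Z charged is 45.0 µM in beta, in epsilon and in the flask. Compare how fast E climbs over one stretch, between 0.500 h and 1.00 h: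

rise in beta = 16 percentage points
rise in epsilon = 15 points
epsilon over beta = 0.943

From beta to epsilon G goes up by 8.00 µM, and one for one that would take 25.8% of the Z still working in beta. Yet the rise shrinks by 5.70%, less than that. These two numbers do not fit one for one.

They fit if a part of G stays free. Call the fraction of the G charged that sits on Z as D the bound share of G, take it as the same in beta and epsilon, and let the rise go with the catalyst not held in D, which is off-cycle:

(Z charged − share × G in epsilon) / (Z charged − share × G in beta) = 0.943
bound share = 29.1%

This is a rough reading, since each rise carries two readings with a scatter of 0.5 points. For the flask, with 29 µM of G, it leaves a working share of catalyst of 81.2%. Counting one for one would leave 35.6%, which is lower.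

The forecast puts the most E at 2.3 h, at 45.4%, with the window asked for open from 1.6 h to 3.2 h. On G it holds that “G is weak or only partly binding”.

    X + Z ⇌ J (K = 52.0 /M, k = 14000 /M/min)
    J ⇌ Z + E (K = 0.0330 M, k = 19.0 /min)
    Z + G ⇌ D, settled at all times (K = 27000 /M)
    Z → L (k = 1.60 × 10⁻⁵ /min)
    2 X → Q (k = 0.140 /M/min)

The flask peaks at 44.2% after 2.16 h, and the window runs from 1.45 h to 3.53 h, so the forecast holds within its margins. At that best time X is still 25.8% and Q is 30.0%. The working share leaves 18.8% of the catalyst in D, and at that best time the flask holds 22.9% there. In a neighbouring flask with 0.17 mol% of Z, the same bound share leaves 11.0% in D. That flask reaches 50.4% of E, and at 4.00 h it holds 19.0% of its catalyst in D.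

Readings and results are simulated with constants of no real substance.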